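# Proposed synthesis of CNP0375196.1 by sulfinyl-carbanion desymmetrisation of a 3-aryloxy-3-methyloxetane

## The problem

The target 20 is a 2H-chromene (O1, C2, C3=C4, C4a, C5 to C8, C8a) with an acetyl group on C6 and a free hydroxyl on C7. C2 carries a methyl group and an oxymethylene that is esterified with (E)-ferulic acid. The bicyclic skeleton is easy; the difficulty lies in C2, the only stereocentre. It is fully substituted, oxygen-bearing and R-configured, and the target offers no second stereocentre from which it could be derived, so its sense must come from a reagent, a catalyst, an auxiliary or the chiral pool. C2 is also fragile once formed: the O1–C2 bond is tertiary and allylic, so strong acid (ionisation) or light and prolonged heating (6π ring opening to an ortho-quinone methide and reclosure) can racemise it. The cinnamate ester is sensitive to base, nucleophiles and alcoholysis. The methyl ketone has α-protons that rule out strong base once it is in place, so the acetyl group must arrive late or travel masked. The enabling feature is the substitution pattern of C2: besides O1 and methyl it bears two one-carbon arms, ring carbon C3 and the exocyclic CH2O. Tied together through that oxygen, they make C2 the 3-position of an achiral 3-aryloxy-3-methyloxetane. A carbon nucleophile placed on C4 that opens this oxetane at one of its two enantiotopic methylenes creates the stereocentre, closes the pyran ring and frees the hydroxymethyl group in one event.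

## Retrosynthesis

**Unmasking.** Target 20 is traced to the bis-MOM ether 19 by cutting the two O–CH2OMe acetal bonds. Ketone 19 is traced to aryl bromide 17 by cutting the C6–C(acyl) bond, with enol ether 18 as the coupling product. MOM is preferred to silyl ethers, which would not survive the alkoxide chemistry early in the route, and to benzyl ethers, which cannot be removed beside three alkenes. A bromide is preferred to a ketal-masked acetyl group because it has no acidic protons, is inert to an amide base, and is installed by simple bromination of the starting phenol. The forward steps must be a neutral cross-coupling and one mild acid treatment.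

**Ester.** Bromide 17 is cut at the acyl–oxygen bond into chromene alcohol 13 and the protected ferulic acid 16, which comes from ferulic acid 14 through ester 15. Attaching the cinnamate after the carbanion chemistry keeps a Michael acceptor and a base-labile ester away from the amide base. The precursor 13 is a small bromochromene with one free alcohol. The forward reaction must acylate a β-branched primary alcohol without acid or strong base.

**Alkene.** The C3=C4 double bond of 13 is traced to a C4 sulfoxide in chroman 12 (C4–S and C3–H cut). A selenoxide or halide at C4 would also eliminate, but only the sulfoxide can first make C4 a carbanion and carry stereochemical information. The forward elimination can only run toward C3, and either C4 epimer serves.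

**Key disconnection.** Chroman 12 is cut at C3–C4. The nucleophile is the lithiated sulfoxide 11, made from sulfoxide 10; the electrophile is an oxetane methylene in the same molecule. The neighbouring cuts (O1–C2 or C8a–O1) need C2 to be preset. This cut creates C2 in the ring-forming step from a precursor whose only stereocentre is sulfur. It removes one ring and two carbon stereocentres. The forward reaction must open a strained ether at a methylene next to a quaternary carbon and must choose one of two diastereotopic methylenes under control of sulfur.

**Sulfur stereocentre.** Sulfoxide 10 is traced to sulfide 9 (S–O bond) and 9 to benzylic alcohol 7 and disulfide 8 (benzylic C–S bond). Catalytic asymmetric oxidation gives either antipode by choice of ligand. The classical tartrate ligand is poorly selective for aryl benzyl sulfides, so a 1,2-diaryl diol ligand is specified. The C–S bond must be formed without a labile, electron-rich benzyl halide.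

**Aryl ether and arene.** Alcohol 7 comes from aldehyde 6. The C8a–O1 bond of 6 is cut to fluoro aldehyde 3 and 3-methyloxetan-3-ol 4, used as its sodium alkoxide 5. A tertiary oxetanyl carbon cannot be the electrophile, so the aryl carbon must be; the formyl group that later becomes C4 activates the ortho fluoride. Aldehyde 3 comes from bromophenol 2 by MOM protection and 2 from commercial 2-fluoro-4-hydroxybenzaldehyde 1 by bromination.

## Roads not taken

**Alternative 1:** The cut is the C3=C4 double bond. Diene A1 (a vinyl group on the tertiary ether carbon and one on C4a) would be closed by ring-closing metathesis with the second-generation Grubbs catalyst RuCl2(=CHPh)(PCy3)(H2IMes), giving the silyl ether A2 of the target with loss of ethene.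
- Merits: metathesis to 2,2-disubstituted 2H-chromenes is among the most dependable ring closures. It is neutral, tolerates ketone, phenol and ester, and neither creates nor endangers a stereocentre, so the acetyl group could be carried unmasked.
- Weak points: the stereochemical problem is moved, not solved. A1 needs an enantiopure tertiary allylic aryl ether, made by arylating a hindered, enantiopure tertiary alkoxide that itself takes several steps from a chiral epoxide. The neighbouring oxygen needs a protecting group that cannot migrate to that alkoxide.
- Comparison: the ring closure of this road is more reliable than that of the chosen plan, and its chemistry is kept as the fallback for step 7. The chosen plan creates the quaternary centre from an achiral commercial oxetanol during ring formation, reaches both antipodes from one catalytic oxidation, and needs no chiral building block. The step counts are comparable.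

**Alternative 2:** The cut is the O1–C2 bond. The 2,3-epoxy alcohol A3 (accessible by Sharpless epoxidation) would be activated by camphorsulfonic acid, and the C8a hydroxyl would attack tertiary C2 with inversion to give chroman-3-ol A4.
- Merits: the epoxidation sets configuration by well-understood reagent control, acid steers the phenol to the tertiary carbon, and the acetyl group is in place from the start.
- Weak points: the attacking phenol is para to the acetyl group and therefore a poor nucleophile. Attack at C3 to give a dihydrobenzofuran competes. Substitution at a tertiary carbon under acid has ionisation character, so clean inversion is not assured. A4 still lacks the alkene: the C3 hydroxyl must be removed by regioselective dehydration toward C4 in the presence of a primary alcohol and a phenol, which costs several protection and activation steps.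
- Comparison: the key step of this road is better precedented than that of the chosen plan. The chosen plan makes or breaks no bond to C2 once the oxetane is in place, and the alkene emerges from the same group that made the carbanion, so the endgame is shorter.

**Alternative 3:** The cut is the C8a–O1 bond. KN(SiMe3)2 would deprotonate the tertiary alcohol of the Z-alkenyl aryl fluoride A5, and the alkoxide would displace fluoride para to the acetyl group to give the protected chromene A6.
- Merits: the carbinol stereocentre comes from the chiral pool and no bond to it is touched, so erosion is impossible. The acetyl group is used as the activating group, so no latent acetyl and no cross-coupling are needed, and the endgame is short.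
- Weak points: the acetyl group is also the most acidic site. Its enolate is a strong donor para to fluorine and switches off the activation on which the ring closure depends. Activation by one para-acyl group is modest in any case. The Z geometry must be made (partial hydrogenation of an alkyne over palladium on CaCO3 poisoned with Pb(OAc)2) and kept.
- Comparison: this is the shortest road on paper and stereochemically the safest. The chosen plan spends two operations on converting bromide to acetyl, but it has no carbonyl α-proton in its base-mediated step, needs no alkene geometry control, and draws its chirality from a catalyst.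

Key step: step 7

Assumption: the route is written for whichever enantiomer of sulfoxide 10 leads to (2R)-12, and for the hand of the diol catalyst that gives that sulfoxide in step 6.

## Route

Step 1
Reactants: 1 2-fluoro-4-hydroxybenzaldehyde
Product: 2 5-bromo-2-fluoro-4-hydroxybenzaldehyde
Conditions: Br2 (1.0 equiv), AcOH, 15 °C → rt
Reagents that add atoms: bromine, BrBr
Why: Electrophilic aromatic bromination of a phenol: the hydroxyl directs ortho, the para position is blocked by the formyl group, and C5 (para to fluorine, unhindered) is favoured over C3, which lies between fluorine and hydroxyl; one equivalent of bromine limits dibromination.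

Step 2
Reactants: 2 5-bromo-2-fluoro-4-hydroxybenzaldehyde
Product: 3 5-bromo-2-fluoro-4-(methoxymethoxy)benzaldehyde
Conditions: MOMCl, iPr2NEt, CH2Cl2, 0 °C → rt
Reagents that add atoms: chloromethyl methyl ether, COCCl
Why: Williamson-type O-alkylation of the acidic, formyl-conjugated phenol with an α-chloro ether; the MOM ether withstands every basic, reducing, oxidising and organometallic step that follows.

Step 3
Reactants: 3 5-bromo-2-fluoro-4-(methoxymethoxy)benzaldehyde; 4 3-methyloxetan-3-ol
Product: 6 5-bromo-4-(methoxymethoxy)-2-[(3-methyloxetan-3-yl)oxy]benzaldehyde, via sodium 3-methyloxetan-3-olate 5 (not isolated)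
Conditions: 4 (1.3 equiv), NaH, THF, 0 °C; then 3, DMF, 0 → 50 °C
Reagents that add atoms: none
Why: Nucleophilic aromatic substitution by addition–elimination: the ortho formyl group stabilises the Meisenheimer adduct and fluoride is the best leaving group for this mechanism; the tied-back tertiary alkoxide 5 is less hindered than tert-butoxide, has no α-hydrogen with which to reduce the aldehyde, and adds to the carbonyl group only reversibly.

Step 4
Reactants: 6 5-bromo-4-(methoxymethoxy)-2-[(3-methyloxetan-3-yl)oxy]benzaldehyde
Product: 7 {5-bromo-4-(methoxymethoxy)-2-[(3-methyloxetan-3-yl)oxy]phenyl}methanol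
Conditions: NaBH4, MeOH/THF, 0 °C
Reagents that add atoms: none
Why: Hydride reduction of an aromatic aldehyde with NaBH4; aryl bromide, acetal and oxetane are inert.

Step 5
Reactants: 7 {5-bromo-4-(methoxymethoxy)-2-[(3-methyloxetan-3-yl)oxy]phenyl}methanol; 8 bis(4-methylphenyl) disulfide
Product: 9 3-[4-bromo-5-(methoxymethoxy)-2-{[(4-methylphenyl)sulfanyl]methyl}phenoxy]-3-methyloxetane
Conditions: 8 (1.3 equiv), PBu3 (1.4 equiv), THF, rt
Reagents that add atoms: none
Why: Hata-type redox condensation: the phosphine and disulfide give a thiophosphonium thiolate, the benzylic alcohol is activated as its alkoxyphosphonium ion and displaced by thiolate in an SN2 step under neutral conditions, so no labile electron-rich benzyl halide and no acid come near the oxetane.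

Step 6
Reactants: 9 3-[4-bromo-5-(methoxymethoxy)-2-{[(4-methylphenyl)sulfanyl]methyl}phenoxy]-3-methyloxetane
Product: 10 3-[4-bromo-5-(methoxymethoxy)-2-{[(4-methylphenyl)sulfinyl]methyl}phenoxy]-3-methyloxetane
Conditions: Ti(OiPr)4 (5 mol%), threo-1,2-diphenylethane-1,2-diol (10 mol%, enantiomer chosen for the configuration of 10 needed in step 7), t-BuOOH (70% in water, 1.1 equiv), toluene, 0 °C
Reagents that add atoms: tert-butyl hydroperoxide, CC(C)(C)OO
Why: Titanium-catalysed asymmetric sulfoxidation of the modified Kagan type: a chiral peroxotitanium complex delivers oxygen to one lone pair of sulfur; the 1,2-diaryl diol ligand is chosen because aryl benzyl sulfides, poorly differentiated by the tartrate system, are its best substrate class, and the sulfur stereocentre is set by the catalyst, with recrystallisation to raise enantiopurity if needed.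

Step 7
Reactants: 10 3-[4-bromo-5-(methoxymethoxy)-2-{[(4-methylphenyl)sulfinyl]methyl}phenoxy]-3-methyloxetane (the enantiomer that gives (2R)-12)
Product: 12 [(2R)-6-bromo-7-(methoxymethoxy)-2-methyl-4-[(4-methylphenyl)sulfinyl]-3,4-dihydro-2H-chromen-2-yl]methanol (both C4 epimers), via lithiated sulfoxide 11 (not isolated)
Conditions: LiN(iPr)2 (1.1 equiv), THF, −78 °C; then BF3·OEt2 (2 equiv), −78 → −20 °C; aq. NaHCO3
Reagents that add atoms: none
Why: Proposed new method: LiN(iPr)2 removes one of the doubly activated (benzylic, α-sulfinyl) protons of 10 to give lithio sulfoxide 11, BF3·OEt2 then binds the oxetane oxygen, and the carbanion displaces that oxygen from one ring methylene by backside attack, forming the C3–C4 bond and leaving the other methylene as a CH2O–BF3 alkoxide that becomes the hydroxymethyl group on work-up. The closest known reaction types are the BF3-assisted opening of oxetanes by lithiated sulfones, dithianes and related sulfur-stabilised organolithiums, and the acid-catalysed desymmetrisation of 3,3-disubstituted oxetanes by tethered heteroatom nucleophiles; new here is a tethered α-sulfinyl carbanion as the nucleophile and its sulfur stereocentre as the controller. The pyran ring closes in the 6-exo-tet mode (the leaving oxygen lies outside the new ring), driven by release of roughly 105 kJ/mol of oxetane strain, which offsets attack at a methylene next to a quaternary carbon. C2 is set by the choice between the two diastereotopic methylenes: the in-line SN2 geometry places the breaking C–O bond anti to the forming C3–C4 bond, so in the chair-like transition state the oxetane CH2O arm is equatorial and the methyl group axial on C2, and the two methylenes correspond to the two mirror-image chairs. These chairs become diastereomeric because the lithium-bridged α-sulfinyl carbanion reacts through one face, with the p-tolyl group turned away from the electrophile and the sulfinyl group pseudo-equatorial to avoid the axial methyl, so control runs from sulfur to C4 and from C4 to C2. C4 is likewise set under control of sulfur, but its configuration does not matter because both epimers converge in step 8. The selectivity needed is diastereotopic-group selection, together with deprotonation at the benzylic carbon in preference to aryl C–H or C–Br, which an amide base at −78 °C secures; because sulfur is enantiopure, any 2S product is a diastereomer of 12 and is to be removed by chromatography or crystallisation before step 8.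

Step 8
Reactants: 12 [(2R)-6-bromo-7-(methoxymethoxy)-2-methyl-4-[(4-methylphenyl)sulfinyl]-3,4-dihydro-2H-chromen-2-yl]methanol (both C4 epimers)
Product: 13 [(2R)-6-bromo-7-(methoxymethoxy)-2-methyl-2H-chromen-2-yl]methanol
Conditions: toluene, pyridine (0.2 equiv), 100 °C, dark
Reagents that add atoms: none
Why: Thermal syn elimination of a sulfoxide through a five-membered cyclic transition state: each C4 epimer has a C3 hydrogen syn to sulfur, elimination can only run toward C3 because C4a is aromatic, and it is eased by the benzylic C–S bond and the styrene-type conjugation gained; C2 is not involved and the temperature stays below that at which 2H-chromenes ring-open.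

Step 9
Reactants: 14 (E)-ferulic acid
Product: 16 (2E)-3-[3-methoxy-4-(methoxymethoxy)phenyl]prop-2-enoic acid, via methoxymethyl ester 15 (not isolated)
Conditions: MOMCl (2.5 equiv), iPr2NEt, CH2Cl2, 0 °C → rt; then LiOH, THF/MeOH/H2O, rt; 1 M HCl to pH 3, 0 °C
Reagents that add atoms: chloromethyl methyl ether, COCCl; lithium hydroxide, [Li+].[OH-]
Why: Exhaustive O-alkylation of phenol and carboxylate, then saponification, which cleaves only the acetal ester 15 while the aryl MOM ether is stable to hydroxide; the E double bond is untouched.

Step 10
Reactants: 13 [(2R)-6-bromo-7-(methoxymethoxy)-2-methyl-2H-chromen-2-yl]methanol; 16 (2E)-3-[3-methoxy-4-(methoxymethoxy)phenyl]prop-2-enoic acid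
Product: 17 [(2R)-6-bromo-7-(methoxymethoxy)-2-methyl-2H-chromen-2-yl]methyl (2E)-3-[3-methoxy-4-(methoxymethoxy)phenyl]prop-2-enoate
Conditions: DCC (1.2 equiv), DMAP (0.2 equiv), CH2Cl2, 0 °C → rt
Reagents that add atoms: none
Why: Steglich esterification: the O-acylisourea is intercepted by DMAP and the acylpyridinium ion acylates the β-branched primary alcohol under neutral conditions that leave the MOM ethers, the aryl bromide and C2 alone.

Step 11
Reactants: 17 [(2R)-6-bromo-7-(methoxymethoxy)-2-methyl-2H-chromen-2-yl]methyl (2E)-3-[3-methoxy-4-(methoxymethoxy)phenyl]prop-2-enoate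
Product: 19 [(2R)-6-acetyl-7-(methoxymethoxy)-2-methyl-2H-chromen-2-yl]methyl (2E)-3-[3-methoxy-4-(methoxymethoxy)phenyl]prop-2-enoate, via enol ether 18 (not isolated)
Conditions: tributyl(1-ethoxyvinyl)stannane (1.5 equiv), Pd(PPh3)4 (5 mol%), toluene, 100 °C, dark; then 1 M HCl, THF, 0 °C, 20 min
Reagents that add atoms: tributyl(1-ethoxyvinyl)stannane, CCCC[Sn](CCCC)(CCCC)C(=C)OCC; water, O
Why: Stille coupling (oxidative addition into the C6–Br bond, transmetalation of the α-ethoxyvinyl group, reductive elimination) under neutral conditions gives enol ether 18, a masked methyl ketone; brief cold dilute acid hydrolyses this very labile enol ether well before it attacks the MOM acetals or the ester.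

Step 12
Reactants: 19 [(2R)-6-acetyl-7-(methoxymethoxy)-2-methyl-2H-chromen-2-yl]methyl (2E)-3-[3-methoxy-4-(methoxymethoxy)phenyl]prop-2-enoate
Product: 20 [(2R)-6-acetyl-7-hydroxy-2-methyl-2H-chromen-2-yl]methyl (2E)-3-(4-hydroxy-3-methoxyphenyl)prop-2-enoate
Conditions: 3 M aq. HCl, THF, 40 °C, dark
Reagents that add atoms: none
Why: Acid-catalysed acetal hydrolysis removes both MOM groups, the one on C7 first because its phenol becomes hydrogen-bonded to the acetyl carbonyl; water–THF in place of an alcohol excludes ester exchange, and ionisation of the O1–C2 bond is disfavoured by the adjacent acyloxymethyl group and the electron-poor ring, so moderate temperature and exclusion of light should keep C2 intact.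

## Compound list

1 | 2-fluoro-4-hydroxybenzaldehyde | O=Cc1ccc(O)cc1F | starting material
2 | 5-bromo-2-fluoro-4-hydroxybenzaldehyde | O=Cc1cc(Br)c(O)cc1F | intermediate
3 | 5-bromo-2-fluoro-4-(methoxymethoxy)benzaldehyde | O=Cc1cc(Br)c(OCOC)cc1F | intermediate
4 | 3-methyloxetan-3-ol | CC1(O)COC1 | starting material
5 | sodium 3-methyloxetan-3-olate (not isolated) | CC1([O-])COC1.[Na+] | intermediate
6 | 5-bromo-4-(methoxymethoxy)-2-[(3-methyloxetan-3-yl)oxy]benzaldehyde | O=Cc1cc(Br)c(OCOC)cc1OC1(C)COC1 | intermediate
7 | {5-bromo-4-(methoxymethoxy)-2-[(3-methyloxetan-3-yl)oxy]phenyl}methanol | OCc1cc(Br)c(OCOC)cc1OC1(C)COC1 | intermediate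
8 | bis(4-methylphenyl) disulfide | Cc1ccc(SSc2ccc(C)cc2)cc1 | starting material
9 | 3-[4-bromo-5-(methoxymethoxy)-2-{[(4-methylphenyl)sulfanyl]methyl}phenoxy]-3-methyloxetane | Cc1ccc(SCc2cc(Br)c(OCOC)cc2OC2(C)COC2)cc1 | intermediate
10 | 3-[4-bromo-5-(methoxymethoxy)-2-{[(4-methylphenyl)sulfinyl]methyl}phenoxy]-3-methyloxetane (one enantiomer; the structures of 10 to 12 do not show the hand of the sulfinyl group) | CC1(COC1)Oc1cc(OCOC)c(Br)cc1CS(=O)c1ccc(C)cc1 | intermediate
11 | lithiated sulfoxide: 10 with lithium on the benzylic carbon, carbanion carbon not configurationally defined (not isolated) | CC1(COC1)Oc1cc(OCOC)c(Br)cc1C([Li])S(=O)c1ccc(C)cc1 | intermediate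
12 | [(2R)-6-bromo-7-(methoxymethoxy)-2-methyl-4-[(4-methylphenyl)sulfinyl]-3,4-dihydro-2H-chromen-2-yl]methanol, both C4 epimers | OC[C@@]1(C)CC(S(=O)c2ccc(C)cc2)c2cc(Br)c(OCOC)cc2O1 | intermediate
13 | [(2R)-6-bromo-7-(methoxymethoxy)-2-methyl-2H-chromen-2-yl]methanol | OC[C@@]1(C)C=Cc2cc(Br)c(OCOC)cc2O1 | intermediate
14 | (E)-ferulic acid, (2E)-3-(4-hydroxy-3-methoxyphenyl)prop-2-enoic acid | COc1cc(/C=C/C(=O)O)ccc1O | starting material
15 | methoxymethyl (2E)-3-[3-methoxy-4-(methoxymethoxy)phenyl]prop-2-enoate (not isolated) | COCOC(=O)/C=C/c1ccc(OCOC)c(OC)c1 | intermediate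
16 | (2E)-3-[3-methoxy-4-(methoxymethoxy)phenyl]prop-2-enoic acid | COCOc1ccc(/C=C/C(=O)O)cc1OC | intermediate
17 | [(2R)-6-bromo-7-(methoxymethoxy)-2-methyl-2H-chromen-2-yl]methyl (2E)-3-[3-methoxy-4-(methoxymethoxy)phenyl]prop-2-enoate | COCOc1ccc(/C=C/C(=O)OC[C@@]2(C)C=Cc3cc(Br)c(OCOC)cc3O2)cc1OC | intermediate
18 | [(2R)-6-(1-ethoxyethenyl)-7-(methoxymethoxy)-2-methyl-2H-chromen-2-yl]methyl (2E)-3-[3-methoxy-4-(methoxymethoxy)phenyl]prop-2-enoate (not isolated) | COCOc1ccc(/C=C/C(=O)OC[C@@]2(C)C=Cc3cc(C(=C)OCC)c(OCOC)cc3O2)cc1OC | intermediate
19 | [(2R)-6-acetyl-7-(methoxymethoxy)-2-methyl-2H-chromen-2-yl]methyl (2E)-3-[3-methoxy-4-(methoxymethoxy)phenyl]prop-2-enoate | COCOc1ccc(/C=C/C(=O)OC[C@@]2(C)C=Cc3cc(C(C)=O)c(OCOC)cc3O2)cc1OC | intermediate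
20 | [(2R)-6-acetyl-7-hydroxy-2-methyl-2H-chromen-2-yl]methyl (2E)-3-(4-hydroxy-3-methoxyphenyl)prop-2-enoate (CNP0375196.1) | COc1cc(/C=C/C(=O)OC[C@@]2(C)C=Cc3cc(C(C)=O)c(O)cc3O2)ccc1O | target

## Step count and least certain steps

Total: 12 steps. Longest linear sequence: 11 steps (steps 1 to 8 and 10 to 12, from 1 to 20); step 9 is a one-step side branch.

**Step 7 (key step, proposed new method).** Two processes may fail. Proton transfer to, or decomposition of, the BF3-bound carbanion may outpace C–C bond formation at the hindered methylene. Or the sulfur stereocentre may discriminate poorly between the two diastereotopic methylenes, so that much material is lost when the 2S diastereomers are removed. The configuration of 12 can be checked crystallographically through its bromine and sulfur atoms.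

The fallback uses known chemistry only, sets out from 3 and rejoins the route at 13; it buys the C2 stereocentre instead of creating it.
- Commercial (S)-(2-methyloxiran-2-yl)methanol F1 is converted with NaH and 4-methoxybenzyl chloride into ether F2.
- Dimethylsulfonium methylide (Me3SI, n-BuLi, THF) opens F2 at its methylene and eliminates dimethyl sulfide to give the tertiary allylic alcohol F3.
- F3 is deprotonated with NaH and arylated with 3 in DMF, the same substitution as in step 3, to give aldehyde F4. The 4-methoxybenzyl group is chosen because a silyl group would migrate to the tertiary alkoxide.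
- Wittig methylenation (MePPh3Br, KOtBu, THF) gives diene F5.
- Ring-closing metathesis with the second-generation Grubbs catalyst RuCl2(=CHPh)(PCy3)(H2IMes) in CH2Cl2 at 40 °C gives chromene F6.
- Oxidative removal of the 4-methoxybenzyl group with DDQ in CH2Cl2/pH 7 buffer gives 13.

**Step 6.** Oxygen transfer may occur with insufficient facial discrimination, because the ortho oxetanyloxy and MOM oxygens can bind titanium and loosen the chiral environment; the enantiopurity of 10 caps that of 20. The fallback is an Andersen synthesis, which sets out from 7 and rejoins at 10. Alcohol 7 is converted with PPh3 and N-chlorosuccinimide in THF into benzyl chloride F7. Magnesium insertion (Mg turnings, THF, 0 °C, slow addition at high dilution, conditions under which aryl bromides do not insert) gives benzylmagnesium chloride F8. F8 is added at −40 °C to menthyl 4-methylbenzenesulfinate (crystalline diastereomer, of the handedness that delivers the required sulfoxide) and displaces menthoxide with inversion at sulfur to give 10 in enantiopure form; either antipode can be made this way.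

**Step 3.** Substitution may be slow, because the para MOM-oxy group donates into the formyl acceptor, and base-induced degradation of the aldehyde may take over on heating. The fallback sets out from 3 and rejoins at 6, replacing the activating group by one that cannot be degraded. Aldehyde 3 is converted with I2 in aqueous NH3/THF into nitrile F9. F9 is treated with alkoxide 5 in DMF to give the aryl ether nitrile F10. Half-reduction with iBu2AlH in toluene at −78 °C, with hydrolysis of the aldimine, returns aldehyde 6.

**Step 12.** Cleavage of the less labile guaiacol MOM ether may need an acid strength or reaction time at which reversible opening of the O1–C2 bond (racemisation) or hydrolysis of the ester sets in. The fallback sets out from 13 and 14 and rejoins at 20; it carries the ferulate phenol as a fluoride-labile silyl ether, so that only the MOM group ortho to the acetyl group is left for acid.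
- Acid 14 is silylated on both oxygens (t-BuMe2SiCl, imidazole, DMF) to give F11, and K2CO3 in aqueous methanol frees the carboxylic acid again to give F12.
- F12 is coupled with 13 (DCC, DMAP) to give ester F13.
- Stille coupling as in step 11 gives enol ether F14, hydrolysed in the cold to ketone F15.
- Bu4NF buffered with AcOH in THF at 0 °C removes the silyl group to give phenol F16.
- 1 M HCl in THF at room temperature removes the remaining, carbonyl-assisted MOM group to give 20.

## Further compounds

F1 | step 7 | (S)-(2-methyloxiran-2-yl)methanol (purchased) | C[C@]1(CO)CO1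
F2 | step 7 | (2R)-2-{[(4-methoxyphenyl)methoxy]methyl}-2-methyloxirane | C[C@]1(COCc2ccc(OC)cc2)CO1
F3 | step 7 | (2R)-1-[(4-methoxyphenyl)methoxy]-2-methylbut-3-en-2-ol | C=C[C@@](C)(O)COCc1ccc(OC)cc1
F4 | step 7 | 5-bromo-4-(methoxymethoxy)-2-{[(2R)-1-[(4-methoxyphenyl)methoxy]-2-methylbut-3-en-2-yl]oxy}benzaldehyde | O=Cc1cc(Br)c(OCOC)cc1O[C@](C)(C=C)COCc1ccc(OC)cc1
F5 | step 7 | 1-bromo-5-ethenyl-2-(methoxymethoxy)-4-{[(2R)-1-[(4-methoxyphenyl)methoxy]-2-methylbut-3-en-2-yl]oxy}benzene | C=Cc1cc(Br)c(OCOC)cc1O[C@](C)(C=C)COCc1ccc(OC)cc1
F6 | step 7 | (2R)-6-bromo-7-(methoxymethoxy)-2-{[(4-methoxyphenyl)methoxy]methyl}-2-methyl-2H-chromene | COc1ccc(COC[C@@]2(C)C=Cc3cc(Br)c(OCOC)cc3O2)cc1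
F7 | step 6 | 3-[4-bromo-2-(chloromethyl)-5-(methoxymethoxy)phenoxy]-3-methyloxetane | ClCc1cc(Br)c(OCOC)cc1OC1(C)COC1
F8 | step 6 | {5-bromo-4-(methoxymethoxy)-2-[(3-methyloxetan-3-yl)oxy]benzyl}magnesium chloride | Cl[Mg]Cc1cc(Br)c(OCOC)cc1OC1(C)COC1
F9 | step 3 | 5-bromo-2-fluoro-4-(methoxymethoxy)benzonitrile | N#Cc1cc(Br)c(OCOC)cc1F
F10 | step 3 | 5-bromo-4-(methoxymethoxy)-2-[(3-methyloxetan-3-yl)oxy]benzonitrile | N#Cc1cc(Br)c(OCOC)cc1OC1(C)COC1
F11 | step 12 | tert-butyldimethylsilyl (2E)-3-{4-[(tert-butyldimethylsilyl)oxy]-3-methoxyphenyl}prop-2-enoate | COc1cc(/C=C/C(=O)O[Si](C)(C)C(C)(C)C)ccc1O[Si](C)(C)C(C)(C)C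
F12 | step 12 | (2E)-3-{4-[(tert-butyldimethylsilyl)oxy]-3-methoxyphenyl}prop-2-enoic acid | COc1cc(/C=C/C(=O)O)ccc1O[Si](C)(C)C(C)(C)C
F13 | step 12 | [(2R)-6-bromo-7-(methoxymethoxy)-2-methyl-2H-chromen-2-yl]methyl (2E)-3-{4-[(tert-butyldimethylsilyl)oxy]-3-methoxyphenyl}prop-2-enoate | COc1cc(/C=C/C(=O)OC[C@@]2(C)C=Cc3cc(Br)c(OCOC)cc3O2)ccc1O[Si](C)(C)C(C)(C)C
F14 | step 12 | [(2R)-6-(1-ethoxyethenyl)-7-(methoxymethoxy)-2-methyl-2H-chromen-2-yl]methyl (2E)-3-{4-[(tert-butyldimethylsilyl)oxy]-3-methoxyphenyl}prop-2-enoate | COc1cc(/C=C/C(=O)OC[C@@]2(C)C=Cc3cc(C(=C)OCC)c(OCOC)cc3O2)ccc1O[Si](C)(C)C(C)(C)C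
F15 | step 12 | [(2R)-6-acetyl-7-(methoxymethoxy)-2-methyl-2H-chromen-2-yl]methyl (2E)-3-{4-[(tert-butyldimethylsilyl)oxy]-3-methoxyphenyl}prop-2-enoate | COc1cc(/C=C/C(=O)OC[C@@]2(C)C=Cc3cc(C(C)=O)c(OCOC)cc3O2)ccc1O[Si](C)(C)C(C)(C)C
F16 | step 12 | [(2R)-6-acetyl-7-(methoxymethoxy)-2-methyl-2H-chromen-2-yl]methyl (2E)-3-(4-hydroxy-3-methoxyphenyl)prop-2-enoate | COc1cc(/C=C/C(=O)OC[C@@]2(C)C=Cc3cc(C(C)=O)c(OCOC)cc3O2)ccc1O
A1 | alternative 1 | (2R)-2-(4-acetyl-2-ethenyl-5-hydroxyphenoxy)-2-methylbut-3-en-1-yl (2E)-3-{4-[(tert-butyldimethylsilyl)oxy]-3-methoxyphenyl}prop-2-enoate | COc1cc(/C=C/C(=O)OC[C@@](C)(C=C)Oc2cc(O)c(C(C)=O)cc2C=C)ccc1O[Si](C)(C)C(C)(C)C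
A2 | alternative 1 | [(2R)-6-acetyl-7-hydroxy-2-methyl-2H-chromen-2-yl]methyl (2E)-3-{4-[(tert-butyldimethylsilyl)oxy]-3-methoxyphenyl}prop-2-enoate | COc1cc(/C=C/C(=O)OC[C@@]2(C)C=Cc3cc(C(C)=O)c(O)cc3O2)ccc1O[Si](C)(C)C(C)(C)C
A3 | alternative 2 | [(2R,3R)-3-[(5-acetyl-2,4-dihydroxyphenyl)methyl]-2-methyloxiran-2-yl]methanol | OC[C@@]1(C)O[C@@H]1Cc1cc(C(C)=O)c(O)cc1O
A4 | alternative 2 | 1-[(2S,3R)-3,7-dihydroxy-2-(hydroxymethyl)-2-methyl-3,4-dihydro-2H-chromen-6-yl]ethan-1-one | OC[C@@]1(C)[C@H](O)Cc2cc(C(C)=O)c(O)cc2O1
A5 | alternative 3 | 1-{4-fluoro-5-[(1Z,3R)-3-hydroxy-4-[(4-methoxyphenyl)methoxy]-3-methylbut-1-en-1-yl]-2-(methoxymethoxy)phenyl}ethan-1-one | COc1ccc(COC[C@](C)(O)/C=C\c2cc(C(C)=O)c(OCOC)cc2F)cc1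
A6 | alternative 3 | 1-[(2R)-7-(methoxymethoxy)-2-{[(4-methoxyphenyl)methoxy]methyl}-2-methyl-2H-chromen-6-yl]ethan-1-one | COc1ccc(COC[C@@]2(C)C=Cc3cc(C(C)=O)c(OCOC)cc3O2)cc1
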